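(All runs are simulated from invented constants, and the scatter is random.)

The ratio of reagent to substrate was 0.230 in maple and 3.70 in birch, and I took that ratio as my way into the new flasks.

| flask | substrate | reagent | free catalyst | remark | time |
|---|---|---|---|---|---|
| maple | 0.27 M (fed, over 1.0 min) | 0.062 M | 6.8 mM | run made earlier |  |
| larch | 0.27 M (fed, over 1.0 min) | 0.26 M | 6.8 mM | run made earlier |  |
| birch | 0.27 M (fed, over 1.0 min) | 1 M | 6.8 mM | run made earlier |  |
| ash | 0.52 M (fed, over 1.0 min) | 0.257 M | 6.8 mM | run made earlier |  |
| ochre | 0.80 M (fed, over 1.0 min) | 0.400 M | 5.0 mM |  | 2.0 min |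
| amber | 0.27 M (fed, over 2.0 min) | 1.00 M | 1.5 mM |  | 2.0 min |
| green | 0.27 M (fed, over 1.0 min) | 0.257 M | 6.8 mM |  | 2.0 min |
| violet | 0.27 M (fed, over 1.0 min) | 0.0600 M | 6.8 mM |  | 2.0 min |
| teal | 0.20 M (fed, over 3.0 min) | 0.400 M | 6.8 mM |  | 2.0 min |
| red | 0.80 M (fed, over 1.0 min) | 0.150 M | 20 mM |  | 2.0 min |

| run | time / s | target / % | over-reaction product / % | substrate / % |
|---|---|---|---|---|
| maple | 10.0 | 11.4 | 0.8 | 4.2 |
| maple | 20.0 | 20.2 | 0.7 | 11.8 |
| maple | 40.0 | 19.5 | 0.8 | 45.9 |
| maple | 60.0 | 20.0 | 1.2 | 77.4 |
| maple | 80.0 | 19.6 | 0.9 | 77.2 |
| larch | 10.0 | 9.4 | 5.3 | 1.7 |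
| larch | 12.0 | 11.5 | 6.8 | 0.3 |
| larch | 25.0 | 19.9 | 19.3 | 1.5 |
| larch | 40.0 | 34.9 | 28.9 | 2.5 |
| larch | 80.0 | 40.9 | 25.4 | 30.0 |
| birch | 10.0 | 5.1 | 10.7 | 0 |
| birch | 20.0 | 4.9 | 25.4 | 2.0 |
| birch | 40.0 | 5.9 | 58.1 | 3.5 |
| birch | 60.0 | 8.9 | 91.5 | 1.6 |
| birch | 80.0 | 0 | 100.4 | 0 |
| ash | 15.0 | 10.3 | 6.3 | 6.5 |
| ash | 30.0 | 20.1 | 11.7 | 16.6 |
| ash | 50.0 | 25.9 | 12.2 | 46.2 |
| ash | 60.0 | 24.6 | 13.2 | 63.6 |
| ash | 80.0 | 24.2 | 12.6 | 63.5 |

(standard deviation of a reading: 1 percentage point)

- percentages count the substrate that a species holds: one resting dimer counts as two
- the analysis behind the earlier runs scatters by 1 percentage point, standard deviation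
- steps thought possible: reagent + free catalyst -> catalyst intermediate A; substrate + catalyst intermediate A -> catalyst intermediate B; catalyst intermediate B -> catalyst intermediate C; catalyst intermediate C -> free catalyst + target; reagent + target -> over-reaction product; 2 catalyst intermediate B <-> resting dimer
- percentages count the whole charge, also what has not yet gone in
- no earlier run changes the charge of free catalyst; that part of a forecast is a guess

- ranking by share of target in all that became target or over-reaction product, from high to low, at 2.0 min (ochre / amber / green / violet / teal / red)
- the share of target in all that became target or over-reaction product of the flask you put first, at 2.0 min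
- the share of target in all that became target or over-reaction product of the flask you put last, at 2.0 min

What looked wrong was this: reagent makes target, yet at 80.0 s maple, charged with 0.062 M of reagent, held 19.6% target, while birch, with 16.1 times that charge, held 0% target and 100.4% over-reaction product.

I cleared this up by comparing two rates at one moment, the rate r at which target is made and the rate kO[reagent][target] at which it is lost. From the rise of over-reaction product in birch between 20.0 s and 60.0 s, with [reagent] taken at 40.0 s from the balance of target plus twice over-reaction product, I read kO as 0.418 L mol⁻¹ s⁻¹, a reading that carries the scatter of a single target value. The first maple reading of target plus over-reaction product gave r as 3.29 mM s⁻¹, so I reckoned that in violet, a near copy of maple with 0.0600 M of reagent as the limiting reagent, the charge lasts about 18.2 s at that rate, and maple's target read 20.2% at 20.0 s and 19.5% at 40.0 s, so it had stopped rising by about then.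

Then I asked how the comparison drifts. The ratio of loss to making starts at zero with [target] at zero and returns to zero with [reagent] at zero, and if [target] rises and [reagent] falls in straight lines, its average is kO times the square of the reagent charge, divided by 6 r. For violet this came to 0.0761, which I call the leak number, the over-reaction product made per target made over the life of the reagent charge. Each over-reaction product comes from a target already made, so my share for violet was one minus the leak number, 92.4%. In amber the reagent charge exceeds twice the substrate, so the leak number does not apply there.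

The forecast ranked violet > red > green > ochre > teal > amber, with 95% at the top (range 92% to 97.5%) and 4% at the bottom (range 2.5% to 6.5%), saying of its first flask “Violet repeats maple”, and its top figure stood higher than my share for violet.

The simulation gave violet > red > green > ochre > teal > amber, with 94.3% for violet and 3.75% for amber.

    reagent + free catalyst → catalyst intermediate A (k = 52.0 L mol⁻¹ s⁻¹)
    substrate + catalyst intermediate A → catalyst intermediate B (k = 500 L mol⁻¹ s⁻¹)
    catalyst intermediate B → catalyst intermediate C (k = 2.00 s⁻¹)
    catalyst intermediate C → free catalyst + target (k = 6.90 s⁻¹)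
    reagent + target → over-reaction product (k = 0.400 L mol⁻¹ s⁻¹)
    2 catalyst intermediate B ⇌ resting dimer, settled at all times (K = 72.0 L mol⁻¹)

Violet ended with 0% of its reagent, and that depletion was the main reason for its share: with the depletion taken away, the share fell from 94.3% to 13.2%, while the resting dimer made no difference to it. Against my leak number of 0.0761, violet's share left 5.7 percentage points over-reaction product per target made. For a neighbour of violet charged with 0.10 M of reagent, I took the rate 3.97 mM s⁻¹ read from larch, which made the leak number 0.175 and the share 82.5%, and that flask gave 87.7%.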